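All runs come from a simulation for substances that don't exist, and the scatter is random.

Percentage points per hour of left-handed product are what we watch in the violet flask. A racemate of the two substrates meets a single-handed coupling partner.

all flasks: left-handed substrate 0.10 M; right-handed substrate 0.10 M

| run | coupling partner | temperature | remark | time |
|---|---|---|---|---|
| violet | 0.20 M | 25 °C | the very flask that is asked about, followed so far |  |
| blue | 0.30 M | 10 °C | run made earlier |  |
| flask | 0.200 M | 25 °C |  | 5.0 h |

violet run (percent of the left-handed substrate and right-handed substrate together charged)

| time / h | left-handed product / % | left-handed substrate / % |
|---|---|---|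
| 1.00 | 53.6 | 0.2 |
| 2.00 | 56.8 | 0.3 |
| 3.00 | 59.0 | 0.8 |
| 4.00 | 60.7 | 0.3 |

blue run (percent of the left-handed substrate and right-handed substrate together charged)

| time / min | left-handed product / % | left-handed substrate / % |
|---|---|---|
| 10.0 | 45.1 | 4.2 |
| 30.0 | 50.3 | 0 |
| 50.0 | 50.2 | 0 |
| 80.0 | 50.5 | 0.4 |

(readings scatter by 0.3 percentage points)

- coupling partner is single-handed; left-handed substrate and right-handed substrate are mirror images of each other, charged as a racemate, each of them at the stated concentration
- left-handed product that was removed still counts
- additions bring no volume worth counting
- the handed part of coupling partner does not stay in what it makes, so the products of the two hands are mirror images too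

- Wednesday's: at 5.0 h add coupling partner, 100% of the amount charged, then wait 5.0 h
- Monday's: at 5.0 h take out 90% of the left-handed product then present, then wait 5.0 h
- Sunday's: change nothing and wait 5.0 h more
- Friday's: at 5.0 h raise the temperature by 20 K, then wait 5.0 h

- left-handed product, in percent of the left-handed substrate and right-handed substrate together first charged, at 5.0 h
- the remedy with the largest gain of left-handed product, or "none" below 2 percentage points (Wednesday's / Monday's / Sunday's / Friday's / none)
- left-handed product present, with what was taken out counted in, in percent of the left-handed substrate and right-handed substrate together first charged, after Wednesday's
- left-handed product present, with what was taken out counted in, in percent of the left-handed substrate and right-handed substrate together first charged, after Monday's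

We work with what is left. At 4.00 h the violet run reads 60.7% left-handed product and 0.3% left-handed substrate, so 39.0% of the charge is neither. Left-handed substrate reads 0.8% at most while the product passes the left-handed charge, so right-handed substrate must be inverting and feeding it (dynamic kinetic resolution). The hourly gain then measures the right-handed substrate standing. That gain falls from 3.2 percentage points to 1.7 points across the run, which gives the feed half-life τ, the time in which the hourly gain drops by a factor of 2: 2.19 h, a reading with that scatter in it.

But a feed with this half-life has about 5.4 points still to give, far less than the open 39.0%. The two numbers fit if right-handed substrate also leaves by direct coupling to right-handed product, which we do not read. So τ belongs to a pool drained two ways.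

Shrinking the last hourly gain by τ, we expect 61.9% at 5.0 h. The blue run, colder and richer in coupling partner than the violet run, gained 0.2 points in 50.0 min, against a scatter of 0.3 points. We would bet on Friday's, though those two runs differ in two settings.

The forecast says 62.2% at 5.0 h, 64.5% after Wednesday's and 73% after Monday's, and it names Monday's: “Removing product protects it, giving about 73%.”

The flask gives 61.8%, 63.4% after Wednesday's and 65.7% after Monday's. The largest gain is Friday's, at 9.7 points.

    coupling partner + right-handed substrate → right-handed product (k = 0.0670 /M/min, Ea = 55.0 kJ/mol)
    coupling partner + left-handed substrate → left-handed product (k = 2.90 /M/min, Ea = 50.0 kJ/mol)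
    left-handed substrate ⇌ right-handed substrate (k = 0.00180 /min, Ea = 108 kJ/mol)
    coupling partner → decomposition product (k = 6.30 × 10⁻⁶ /min, Ea = 111 kJ/mol)
    (constants at 25 °C)

In the violet flask at 0.0343 h, right-handed substrate has a half-life of 1.3 h by direct coupling but 6.42 h by inversion, and τ of 2.19 h lies between them. At 5.00 h that flask holds 26.6% right-handed product beside 11.3% right-handed substrate. In the neighbour flask with 0.34 M of coupling partner, the 1.11% of right-handed substrate left corresponds to a half-life, averaged over its time, of 0.910 h, shorter than τ, and left-handed product stands at 56.0% beside 42.9% right-handed product.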